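Monomer in chains is the product, and a chain's length is that amount over the chains begun. I take one chain per initiator used and no chain dying. The length is then the charge ratio, free monomer charged over initiator charged, 500, times the part of the free monomer in chains, divided by the part of the initiator used.

| setting | summer | dawn | flask |
|---|---|---|---|
| free monomer | 0.18 M | 0.090 M | 0.18 M |
| initiator | 0.36 mM | 0.36 mM | 0.36 mM |
| remark | the very flask that is asked about, followed so far | run made earlier |  |
| time |  |  | 30 h |

| run | time / h | monomer in chains / % | free monomer / % |
|---|---|---|---|
| summer | 1.00 | 0.1 | 99.7 |
| summer | 3.00 | 1.6 | 98.3 |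
| summer | 6.00 | 5.2 | 94.4 |
| summer | 8.00 | 8.7 | 90.6 |
| summer | 12.0 | 17.5 | 81.4 |
| dawn | 1.50 | 0.4 | 99.7 |
| dawn | 3.00 | 0.4 | 99.1 |
| dawn | 6.00 | 3.0 | 97.3 |
| dawn | 12.0 | 9.7 | 89.1 |
| dawn | 20.0 | 24.0 | 75.1 |

(scatter of a reading: 0.3 percentage points)
1. whether the average number of monomer units in a chain (chains begun, living or dead) reaches 300 by 30 h (yes / no)
2. average number of monomer units in a chain (chains begun, living or dead) at 30 h
- the average divides the monomer in chains by the number of chains begun, living and dead together
- the earlier runs do not show the number of chains; that part of a forecast is a guess

1. The start is flat. In the summer run the logarithmic loss of free monomer rises with time squared, as half the square of time over a constant of 17.7 h. The dawn run, with half the charge, loses half as much by 6.00 h. So I take chains to begin in proportion to free monomer, and the loss to be pseudo-first-order in free monomer on the chains begun.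

2. The knee comes next. The summer hourly loss goes from 0.0205 /h to 0.0268 /h, so the curvature sags to 0.648 of its starting value. Allowing for the free monomer gone, about 28.4% of the initiator is used there, a rough reading.

3. Those readings give B, the hourly loss with the initiator fully used over the starting hourly use of initiator: 2.16. Dividing the two rate laws removes time, so with x reacted and f used, x ≈ B·f·f/2·(1 + 2f/3).

4. The crossing: 300 needs x/f = 0.600. The leading term gives f = 0.556, the correction 0.405, so x = 24.3%, near 14.7 h in the summer flask.

5. The far end: holding the last hourly loss leaves 50.3% free monomer at 30 h. The rule then gives a length near 442, low because the hourly loss is still rising. I say yes.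

The forecast says yes with 750, above my figure, and notes: “The runs cannot separate these two causes.”

The flask gives yes and 551.

    free monomer + initiator → living end + monomer in chains (k = 5.50 × 10⁻⁵ /M/s)
    free monomer + living end → monomer in chains + living end, rate k2*[living end]*[free monomer] (k = 0.0690 /M/s)
    free monomer → uncatalysed product (k = 2.20 × 10⁻⁷ /s)

At 30.0 h the flask holds 59.6% of the charged free monomer in chains and 46.0% of its initiator, so the charge ratio gives 551, and the length passed 300 at 13.6 h with 22.5% reacted, against my 24.3%. At 30.0 h growth uses free monomer 61 times as fast as the uncatalysed turning, whose product stands at 1.73%.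

(Readings and results are simulated with made-up constants; scatter was added.)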